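The ratio I watch is [complex with one exchanged] / [starting complex] at the top of the complex's curve. You want a quick number, and your hunch is that more scavenger carries the reaction further. At 40.0 h, theta, alpha and epsilon read 8%, 10% and 8% of starting complex.

| setting | theta | alpha | epsilon | ash | cedar | oak |
|---|---|---|---|---|---|---|
| starting complex | 0.010 M | 0.010 M | 0.010 M | 0.010 M | 0.010 M | 0.010 M |
| incoming ligand | 0.025 M | 0.025 M | 0.025 M | 0.0250 M | 0.0250 M | 0.0250 M |
| leaving ligand | 5 mM | 5 mM | 5 mM | 5.00 mM | 5.00 mM | 5.00 mM |
| scavenger | 6.5 mM | 6.9 mM | 13 mM | 7.50 mM | 11.0 mM | 5.00 mM |
| remark | run made earlier | run made earlier | run made earlier |  |  |  |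
| time |  |  |  | 40 h | 40 h | 40 h |

- theta (time / h: starting complex / %, complex with one exchanged / %): 4.00: 41, 14; 10.0: 28, 25; 20.0: 19, 26; 30.0: 13, 23; 40.0: 8, 19
- alpha (time / h: starting complex / %, complex with one exchanged / %): 4.00: 42, 16; 10.0: 28, 24; 20.0: 18, 25; 30.0: 13, 24; 40.0: 10, 20
- epsilon (time / h: starting complex / %, complex with one exchanged / %): 8.00: 39, 23; 15.0: 26, 31; 25.0: 19, 30; 30.0: 15, 26; 40.0: 8, 22

(readings scatter by 1.5 percentage points)

- a reading or a percentage of leaving ligand counts all its forms, free or not
- what has gone from starting complex into another species counts as reacted, even if it can come back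
- a reading of starting complex is of its free form alone

* part of the starting complex that has reacted at the end, ash
* part of the starting complex that has reacted at the end, cedar
* part of the starting complex that has reacted at the end, oak
* what raising the concentration of scavenger from its lowest to its highest value here does to the part of the starting complex that has reacted (changes below 5 percentage points count as none) (it rises / it falls / no change)

At the top of its curve, the complex with one exchanged is made as fast as it is used. I treat both steps as pseudo-first-order: making goes with [starting complex], using with [complex with one exchanged]. The two rates are equal there, so time drops out, and the concentration ratio at the top equals the making constant over the using constant.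

theta, 20.0 h: 26% / 19% = 1.37

alpha, 20.0 h: 25% / 18% = 1.39

epsilon, 15.0 h: 31% / 26% = 1.19

epsilon, 25.0 h: 30% / 19% = 1.58

I call the theta value the crossover ratio. Each reading behind it carries 1.5 percentage points. Epsilon has twice theta's scavenger, and its top lies between its two readings, which bracket that value. So I read the crossover ratio as not moving with scavenger. With these charges, I expect a flask whose ratio stands above this reading to have its complex falling.

My forecast is 91% for ash, 91% for cedar and 91% for oak, with the trend no change, because the end readings are “flat within the 1.5-point error”.

    leaving ligand + starting complex ⇌ idle adduct, settled at all times (K = 810 M⁻¹)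
    starting complex + incoming ligand ⇌ leaving ligand + complex with one exchanged (K = 0.592, k = 0.0611 M⁻¹ min⁻¹)
    complex with one exchanged → over-reaction product (k = 7.75 × 10⁻⁴ min⁻¹)
    scavenger + leaving ligand → scavenged by-product (k = 0.845 M⁻¹ min⁻¹)
    2 starting complex → self-condensation product (k = 0.0195 M⁻¹ min⁻¹)
    complex with one exchanged + incoming ligand ⇌ leaving ligand + complex with two exchanged (K = 0.190, k = 0.00214 M⁻¹ min⁻¹)

The flasks give 89.4% for ash, 88.9% for cedar and 89.8% for oak, and the trend is no change, at −0.94 points. To move ash's reacted part by 5 points, the reading has to go to 26.9 h or 71.6 h, or incoming ligand to 0.0174 M or 0.0451 M. In ash the scavenger step has 78% of its turnover to the end behind it by 20.0 h, when the ratio stands at 1.39, level with the crossover ratio of 1.37. Over-reaction product then climbs from 20.0% to 42.0% by 40.0 h, while scavenger falls to 3.35% and the ratio reaches 1.79, above the crossover ratio, with the complex made, net, at 0.482 of its using rate. The same flask stopped at 10.0 h stands at a ratio of 0.850, below the crossover ratio, and at 10.5 h ash makes its complex, net, 1.64 times faster than it uses it.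

The numbers in the tables come from a simulation with made-up constants; the scatter is artificial.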